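**Retrosynthetic overview**
- The C3 ketone comes from an allylic alcohol (MnO2). The ten-membered ring is closed last, at C3–C4, by an intramolecular Ni/Cr (Nozaki–Hiyama–Kishi) coupling of a C4 vinyl iodide with a C3 aldehyde.
- The angelate goes onto the C5 hydroxyl that is set free when a δ-lactone switches to the γ-lactone. The C7–C8 bond and the α-methylene lactone come from a chromium-mediated 2-carboxyallylation that joins fragment A (epoxy aldehyde) to fragment B (3-bromomethyl dihydropyranone).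
- Fragment A: Negishi carboalumination/oxirane opening gives the E-trisubstituted alkene; Shi epoxidation sets C1 and C10.
- Fragment B: C6 comes from (S)-but-3-ene-1,2-diol, C5 from a Felkin–Anh addition, and the dihydropyranone from ring-closing metathesis of a 2-(bromomethyl)acrylate.
- Ring order: epoxide, then dihydropyranone (fragment B), then γ-lactone (at the coupling), then the ten-membered carbocycle.

Assumption (atom labels used below, read from the target SMILES): lactone CH–O = C8, ring CH2 = C9, epoxide C(CH3) = C10, epoxide CH = C1, CH2 = C2, ketone = C3, C(=CH2) = C4, CH(O-angeloyl) = C5, CH(OH) = C6, ring-fusion CH = C7; lactone carbons C11 (α), C12 (C=O), C13 (=CH2); C14 = methyl on C10; C15 = methylene on C4.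

**Fragment A**

Step 1
Reactants: 1 but-3-yn-1-ol
Product: 2 1-[(but-3-yn-1-yloxy)methyl]-4-methoxybenzene
Conditions: NaH, PMBCl, Bu4NI (cat.), THF, 0 °C → rt
Reagents that add atoms: 4-methoxybenzyl chloride, COc1ccc(CCl)cc1
Why: Williamson etherification of the primary alkoxide gives a PMB ether that can later be removed oxidatively without touching a silyl ether or an epoxide.

Step 2
Reactants: 2 1-[(but-3-yn-1-yloxy)methyl]-4-methoxybenzene; 3 oxirane
Product: 6 (3E)-6-[(4-methoxyphenyl)methoxy]-4-methylhex-3-en-1-ol, via alkenyldimethylalane 4 (not isolated), via lithium alkenylalanate 5 (not isolated)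
Conditions: AlMe3 (2 equiv), Cp2ZrCl2 (0.25 equiv), CH2Cl2, 0 °C → rt; evaporate, hexane/THF, n-BuLi, −78 °C; then 3, −78 °C → rt; 1 M HCl work-up
Reagents that add atoms: trimethylaluminium, C[Al](C)C
Why: Negishi zirconium-catalysed carboalumination adds CH3 and Al syn across the alkyne with methyl on the internal carbon, and the derived alanate opens oxirane with retention at the alkenyl carbon, so the C1=C10 alkene is formed as the E isomer only.

Step 3
Reactants: 6 (3E)-6-[(4-methoxyphenyl)methoxy]-4-methylhex-3-en-1-ol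
Product: 7 tert-butyl{[(3E)-6-[(4-methoxyphenyl)methoxy]-4-methylhex-3-en-1-yl]oxy}dimethylsilane
Conditions: TBSCl, imidazole, DMF, rt
Reagents that add atoms: tert-butyldimethylsilyl chloride, CC(C)(C)[Si](C)(C)Cl
Why: Standard silylation protects the C3 hydroxyl with a group orthogonal to the PMB ether at C8.

Step 4
Reactants: 7 tert-butyl{[(3E)-6-[(4-methoxyphenyl)methoxy]-4-methylhex-3-en-1-yl]oxy}dimethylsilane
Product: 8 tert-butyl(2-{(2R,3R)-3-[2-[(4-methoxyphenyl)methoxy]ethyl]-3-methyloxiran-2-yl}ethoxy)dimethylsilane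
Conditions: D-fructose-derived Shi ketone (1,2:4,5-di-O-isopropylidene-β-D-erythro-2,3-hexodiulo-2,6-pyranose, 0.3 equiv), KHSO5 (as Oxone, 2KHSO5·KHSO4·K2SO4), K2CO3, Bu4NHSO4, MeCN/CH2(OMe)2/aq. Na2B4O7–Na2EDTA buffer, 0 °C
Reagents that add atoms: potassium peroxymonosulfate (KHSO5), [K+].[O-]S(=O)(=O)OO
Why: Shi asymmetric epoxidation of the E-trisubstituted alkene through the spiro dioxirane transition state of the D-fructose-derived ketone delivers oxygen to the face that gives the (R,R)-epoxide, setting C1 and C10 by reagent control.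

Step 5
Reactants: 8 tert-butyl(2-{(2R,3R)-3-[2-[(4-methoxyphenyl)methoxy]ethyl]-3-methyloxiran-2-yl}ethoxy)dimethylsilane
Product: 9 2-[(2R,3R)-3-(2-{[tert-butyl(dimethyl)silyl]oxy}ethyl)-2-methyloxiran-2-yl]ethan-1-ol
Conditions: DDQ, CH2Cl2/pH 7 phosphate buffer (10:1), 0 °C
Reagents that add atoms: none
Why: Oxidative PMB cleavage under buffered neutral conditions frees the C8 hydroxyl and leaves the trisubstituted epoxide and the TBS ether intact.

Step 6
Reactants: 9 2-[(2R,3R)-3-(2-{[tert-butyl(dimethyl)silyl]oxy}ethyl)-2-methyloxiran-2-yl]ethan-1-ol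
Product: 10 2-[(2R,3R)-3-(2-{[tert-butyl(dimethyl)silyl]oxy}ethyl)-2-methyloxiran-2-yl]acetaldehyde
Conditions: Dess–Martin periodinane, NaHCO3, CH2Cl2, 0 °C → rt; used at once without chromatography
Reagents that add atoms: none
Why: Buffered Dess–Martin oxidation gives the β,γ-epoxy aldehyde (fragment A) without base or acid that would open the epoxide by β-elimination.

**Fragment B**

Step 7
Reactants: 11 (2S)-but-3-ene-1,2-diol
Product: 12 (3S)-3,4-bis[(triethylsilyl)oxy]but-1-ene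
Conditions: TESCl (2.2 equiv), imidazole, CH2Cl2, 0 °C → rt
Reagents that add atoms: chlorotriethylsilane, CC[Si](Cl)(CC)CC
Why: Double silylation of the chiral-pool diol protects the future C6 hydroxyl and prepares the primary position for direct oxidation; the C6 stereocentre is carried in unchanged.

Step 8
Reactants: 12 (3S)-3,4-bis[(triethylsilyl)oxy]but-1-ene
Product: 13 (2S)-2-[(triethylsilyl)oxy]but-3-enal
Conditions: (COCl)2, DMSO, CH2Cl2, −78 → −40 °C; then iPr2NEt, −78 → 0 °C; used at once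
Reagents that add atoms: none
Why: Under Swern conditions a primary TES ether is cleaved and oxidised directly to the aldehyde while the secondary TES ether survives, and the hindered base at low temperature keeps the α-stereocentre intact.

Step 9
Reactants: 13 (2S)-2-[(triethylsilyl)oxy]but-3-enal; 14 (1-bromoethenyl)trimethylsilane
Product: 16 (3S,4S)-4-[(triethylsilyl)oxy]-2-(trimethylsilyl)hexa-1,5-dien-3-ol, via Grignard reagent 15 (not isolated)
Conditions: 14, Mg, THF, rt → 40 °C; then 13, THF/Et2O, −78 °C; aq. NH4Cl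
Reagents that add atoms: none
Why: Grignard addition of the bulky 1-silylvinyl nucleophile to the non-chelating α-silyloxy aldehyde follows the polar Felkin–Anh model and gives the 3,4-anti alcohol (C5 of the target), the minor syn isomer being removed by chromatography.

Step 10
Reactants: 16 (3S,4S)-4-[(triethylsilyl)oxy]-2-(trimethylsilyl)hexa-1,5-dien-3-ol
Product: 17 (3S,4S)-2-iodo-4-[(triethylsilyl)oxy]hexa-1,5-dien-3-ol
Conditions: NIS, 2,6-lutidine (0.2 equiv), (CF3)2CHOH, 0 °C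
Reagents that add atoms: N-iodosuccinimide, O=C1CCC(=O)N1I
Why: Ipso-iododesilylation is directed to the vinylsilane by the β-silicon effect, so the 1-iodovinyl handle at C4 is installed without touching the plain vinyl group or either stereocentre.

Step 11
Reactants: 17 (3S,4S)-2-iodo-4-[(triethylsilyl)oxy]hexa-1,5-dien-3-ol; 18 2-(bromomethyl)prop-2-enoic acid
Product: 20 (3S,4S)-2-iodo-4-[(triethylsilyl)oxy]hexa-1,5-dien-3-yl 2-(bromomethyl)prop-2-enoate, via acid chloride 19 (not isolated)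
Conditions: 18, (COCl)2, DMF (cat.), CH2Cl2, 0 °C → rt; then 17, 2,6-lutidine, CH2Cl2, −20 °C → rt
Reagents that add atoms: none
Why: Acylation through the acid chloride with a hindered, non-nucleophilic base esterifies the C5 hydroxyl with retention and avoids SN2' attack of an amine on the allylic bromide.

Step 12
Reactants: 20 (3S,4S)-2-iodo-4-[(triethylsilyl)oxy]hexa-1,5-dien-3-yl 2-(bromomethyl)prop-2-enoate
Product: 21 (5S,6S)-3-(bromomethyl)-6-(1-iodoethenyl)-5-[(triethylsilyl)oxy]-5,6-dihydro-2H-pyran-2-one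
Conditions: second-generation Grubbs catalyst RuCl2(H2IMes)(PCy3)(=CHPh) (5 mol %), toluene (5 mM), 80 °C
Reagents that add atoms: none
Why: Ring-closing metathesis between the vinyl group and the acrylate gives the six-membered unsaturated lactone (fragment B) with loss of ethene, the hindered 1-iodovinyl group staying out of the metathesis, and the ring now holds C6 cis to the carbonyl.

**Coupling and endgame**

Step 13
Reactants: 10 2-[(2R,3R)-3-(2-{[tert-butyl(dimethyl)silyl]oxy}ethyl)-2-methyloxiran-2-yl]acetaldehyde; 21 (5S,6S)-3-(bromomethyl)-6-(1-iodoethenyl)-5-[(triethylsilyl)oxy]-5,6-dihydro-2H-pyran-2-one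
Product: 24 (4S,5R)-5-{[(2R,3R)-3-(2-{[tert-butyl(dimethyl)silyl]oxy}ethyl)-2-methyloxiran-2-yl]methyl}-4-{(1S,2S)-2-hydroxy-3-iodo-1-[(triethylsilyl)oxy]but-3-en-1-yl}-3-methylideneoxolan-2-one, via allylchromium dichloride 22 (not isolated), via δ-lactone carbinol 23 (not isolated)
Conditions: CrCl2 (nickel-free, 3 equiv), THF, 0 °C → rt, 10 and 21 added together; pH 7 buffer work-up; then DBU (0.2 equiv), CH2Cl2, 0 °C
Reagents that add atoms: none
Why: In this Nozaki–Hiyama-type chromium-mediated Barbier 2-carboxyallylation, divalent chromium inserts only into the allylic bromide (the vinyl iodide is inert without nickel). The ring-locked, E-crotyl-like allylchromium adds through a Zimmerman–Traxler chair with the aldehyde approaching C7 anti to the neighbouring OTES group, giving the anti C7/C8 adduct. The DBU-catalysed δ-to-γ acyl shift then gives the trans-fused α-methylene-γ-lactone and frees the C5 hydroxyl.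

Step 14
Reactants: 24 (4S,5R)-5-{[(2R,3R)-3-(2-{[tert-butyl(dimethyl)silyl]oxy}ethyl)-2-methyloxiran-2-yl]methyl}-4-{(1S,2S)-2-hydroxy-3-iodo-1-[(triethylsilyl)oxy]but-3-en-1-yl}-3-methylideneoxolan-2-one; 25 (2Z)-2-methylbut-2-enoic acid (angelic acid)
Product: 27 (1S,2S)-1-[(2R,3S)-2-{[(2R,3R)-3-(2-{[tert-butyl(dimethyl)silyl]oxy}ethyl)-2-methyloxiran-2-yl]methyl}-4-methylidene-5-oxooxolan-3-yl]-3-iodo-1-[(triethylsilyl)oxy]but-3-en-2-yl (2Z)-2-methylbut-2-enoate, via mixed anhydride 26 (not isolated)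
Conditions: 25, 2,4,6-trichlorobenzoyl chloride, Et3N, toluene, rt; then 24, toluene, 75 °C (no DMAP)
Reagents that add atoms: none
Why: Yamaguchi-type esterification through the mixed anhydride, run without DMAP, acylates the hindered C5 hydroxyl with retention at C5 and without Z-to-E isomerisation of the angelate.

Step 15
Reactants: 27 (1S,2S)-1-[(2R,3S)-2-{[(2R,3R)-3-(2-{[tert-butyl(dimethyl)silyl]oxy}ethyl)-2-methyloxiran-2-yl]methyl}-4-methylidene-5-oxooxolan-3-yl]-3-iodo-1-[(triethylsilyl)oxy]but-3-en-2-yl (2Z)-2-methylbut-2-enoate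
Product: 28 (1S,2S)-1-hydroxy-1-[(2R,3R)-2-{[(2R,3R)-3-(2-hydroxyethyl)-2-methyloxiran-2-yl]methyl}-4-methylidene-5-oxooxolan-3-yl]-3-iodobut-3-en-2-yl (2Z)-2-methylbut-2-enoate
Conditions: HF·pyridine, pyridine, THF, 0 °C → rt
Reagents that add atoms: none
Why: Buffered fluoride desilylation removes the primary TBS and secondary TES ethers under weakly acidic conditions that do not promote O5-to-O6 acyl migration and that the epoxide tolerates.

Step 16
Reactants: 28 (1S,2S)-1-hydroxy-1-[(2R,3R)-2-{[(2R,3R)-3-(2-hydroxyethyl)-2-methyloxiran-2-yl]methyl}-4-methylidene-5-oxooxolan-3-yl]-3-iodobut-3-en-2-yl (2Z)-2-methylbut-2-enoate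
Product: 29 (1S,2S)-1-hydroxy-3-iodo-1-[(2R,3R)-4-methylidene-2-{[(2R,3R)-2-methyl-3-(2-oxoethyl)oxiran-2-yl]methyl}-5-oxooxolan-3-yl]but-3-en-2-yl (2Z)-2-methylbut-2-enoate
Conditions: TEMPO (0.2 equiv), PhI(OAc)2, CH2Cl2, rt; used at once
Reagents that add atoms: none
Why: The oxoammonium (TEMPO/PhI(OAc)2) oxidation is selective for the primary C3 alcohol over the hindered secondary C6 alcohol and stops at the aldehyde.

Step 17
Reactants: 29 (1S,2S)-1-hydroxy-3-iodo-1-[(2R,3R)-4-methylidene-2-{[(2R,3R)-2-methyl-3-(2-oxoethyl)oxiran-2-yl]methyl}-5-oxooxolan-3-yl]but-3-en-2-yl (2Z)-2-methylbut-2-enoate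
Product: 31 (1R,5R,6S,7R,8R,10R)-5-angeloyloxy-1,10-epoxy-3,6-dihydroxygermacra-4(15),11(13)-dien-12,8-olide (C3 epimer mixture; locants as defined above), via alkenylchromium dichloride 30 (not isolated)
Conditions: CrCl2 (10 equiv), NiCl2 (0.1 equiv), degassed DMSO/THF (3:1), 2 mM, slow addition, rt
Reagents that add atoms: none
Why: In this intramolecular Nozaki–Hiyama–Kishi reaction, zerovalent nickel (formed from NiCl2 and CrCl2) inserts into the C4–I bond and hands the alkenyl group to trivalent chromium, which adds only to the aldehyde under high dilution to close the ten-membered ring; the new C3 carbinol centre is uncontrolled and is erased in step 18.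

Step 18
Reactants: 31 (1R,5R,6S,7R,8R,10R)-5-angeloyloxy-1,10-epoxy-3,6-dihydroxygermacra-4(15),11(13)-dien-12,8-olide (C3 epimer mixture; locants as defined above)
Product: 32 (1R,5R,6S,7R,8R,10R)-5-angeloyloxy-1,10-epoxy-6-hydroxy-3-oxogermacra-4(15),11(13)-dien-12,8-olide (CNP0348992.2; locants as defined above)
Conditions: activated MnO2, CH2Cl2, rt
Reagents that add atoms: none
Why: MnO2 oxidises only the allylic C3 alcohol (the C6 alcohol is not allylic) under neutral conditions, so the β,γ-epoxy ketone, the angelate and the α-methylene lactone survive and both C3 epimers converge on the target.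

**Compound list**

1 | but-3-yn-1-ol | C#CCCO | starting material
2 | 1-[(but-3-yn-1-yloxy)methyl]-4-methoxybenzene | C#CCCOCc1ccc(OC)cc1 | intermediate
3 | oxirane | C1CO1 | starting material
4 | [(1E)-4-[(4-methoxyphenyl)methoxy]-2-methylbut-1-en-1-yl]dimethylalane | C[Al](C)/C=C(\C)CCOCc1ccc(OC)cc1 | intermediate (not isolated)
5 | lithium butyl[(1E)-4-[(4-methoxyphenyl)methoxy]-2-methylbut-1-en-1-yl]dimethylaluminate | [Li+].CCCC[Al-](C)(C)/C=C(\C)CCOCc1ccc(OC)cc1 | intermediate (not isolated)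
6 | (3E)-6-[(4-methoxyphenyl)methoxy]-4-methylhex-3-en-1-ol | OCC/C=C(\C)CCOCc1ccc(OC)cc1 | intermediate
7 | tert-butyl{[(3E)-6-[(4-methoxyphenyl)methoxy]-4-methylhex-3-en-1-yl]oxy}dimethylsilane | CC(C)(C)[Si](C)(C)OCC/C=C(\C)CCOCc1ccc(OC)cc1 | intermediate
8 | tert-butyl(2-{(2R,3R)-3-[2-[(4-methoxyphenyl)methoxy]ethyl]-3-methyloxiran-2-yl}ethoxy)dimethylsilane | COc1ccc(COCC[C@@]2(C)O[C@@H]2CCO[Si](C)(C)C(C)(C)C)cc1 | intermediate
9 | 2-[(2R,3R)-3-(2-{[tert-butyl(dimethyl)silyl]oxy}ethyl)-2-methyloxiran-2-yl]ethan-1-ol | OCC[C@@]1(C)O[C@@H]1CCO[Si](C)(C)C(C)(C)C | intermediate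
10 | 2-[(2R,3R)-3-(2-{[tert-butyl(dimethyl)silyl]oxy}ethyl)-2-methyloxiran-2-yl]acetaldehyde (fragment A) | O=CC[C@@]1(C)O[C@@H]1CCO[Si](C)(C)C(C)(C)C | intermediate
11 | (2S)-but-3-ene-1,2-diol | OC[C@@H](O)C=C | starting material
12 | (3S)-3,4-bis[(triethylsilyl)oxy]but-1-ene | CC[Si](CC)(CC)OC[C@@H](O[Si](CC)(CC)CC)C=C | intermediate
13 | (2S)-2-[(triethylsilyl)oxy]but-3-enal | O=C[C@@H](O[Si](CC)(CC)CC)C=C | intermediate
14 | (1-bromoethenyl)trimethylsilane | C=C(Br)[Si](C)(C)C | starting material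
15 | bromo[1-(trimethylsilyl)ethenyl]magnesium | C=C([Mg]Br)[Si](C)(C)C | intermediate (not isolated)
16 | (3S,4S)-4-[(triethylsilyl)oxy]-2-(trimethylsilyl)hexa-1,5-dien-3-ol | C=C([Si](C)(C)C)[C@@H](O)[C@@H](O[Si](CC)(CC)CC)C=C | intermediate
17 | (3S,4S)-2-iodo-4-[(triethylsilyl)oxy]hexa-1,5-dien-3-ol | C=C(I)[C@@H](O)[C@@H](O[Si](CC)(CC)CC)C=C | intermediate
18 | 2-(bromomethyl)prop-2-enoic acid | C=C(CBr)C(=O)O | starting material
19 | 2-(bromomethyl)prop-2-enoyl chloride | C=C(CBr)C(=O)Cl | intermediate (not isolated)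
20 | (3S,4S)-2-iodo-4-[(triethylsilyl)oxy]hexa-1,5-dien-3-yl 2-(bromomethyl)prop-2-enoate | C=C(CBr)C(=O)O[C@H](C(I)=C)[C@@H](O[Si](CC)(CC)CC)C=C | intermediate
21 | (5S,6S)-3-(bromomethyl)-6-(1-iodoethenyl)-5-[(triethylsilyl)oxy]-5,6-dihydro-2H-pyran-2-one (fragment B) | C=C(I)[C@H]1OC(=O)C(CBr)=C[C@@H]1O[Si](CC)(CC)CC | intermediate
22 | dichloro{[(5S,6S)-6-(1-iodoethenyl)-2-oxo-5-[(triethylsilyl)oxy]-5,6-dihydro-2H-pyran-3-yl]methyl}chromium | C=C(I)[C@H]1OC(=O)C(C[Cr](Cl)Cl)=C[C@@H]1O[Si](CC)(CC)CC | intermediate (not isolated)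
23 | (4S,5S,6S)-4-{(1R)-1-hydroxy-2-[(2R,3R)-3-(2-{[tert-butyl(dimethyl)silyl]oxy}ethyl)-2-methyloxiran-2-yl]ethyl}-6-(1-iodoethenyl)-3-methylidene-5-[(triethylsilyl)oxy]oxan-2-one | C=C1C(=O)O[C@H](C(I)=C)[C@@H](O[Si](CC)(CC)CC)[C@@H]1[C@H](O)C[C@@]2(C)O[C@@H]2CCO[Si](C)(C)C(C)(C)C | intermediate (not isolated)
24 | (4S,5R)-5-{[(2R,3R)-3-(2-{[tert-butyl(dimethyl)silyl]oxy}ethyl)-2-methyloxiran-2-yl]methyl}-4-{(1S,2S)-2-hydroxy-3-iodo-1-[(triethylsilyl)oxy]but-3-en-1-yl}-3-methylideneoxolan-2-one | C=C1C(=O)O[C@H](C[C@@]2(C)O[C@@H]2CCO[Si](C)(C)C(C)(C)C)[C@H]1[C@H](O[Si](CC)(CC)CC)[C@H](O)C(I)=C | intermediate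
25 | (2Z)-2-methylbut-2-enoic acid (angelic acid) | C/C=C(/C)C(=O)O | starting material
26 | (2Z)-2-methylbut-2-enoic 2,4,6-trichlorobenzoic anhydride | C/C=C(/C)C(=O)OC(=O)c1c(Cl)cc(Cl)cc1Cl | intermediate (not isolated)
27 | (1S,2S)-1-[(2R,3S)-2-{[(2R,3R)-3-(2-{[tert-butyl(dimethyl)silyl]oxy}ethyl)-2-methyloxiran-2-yl]methyl}-4-methylidene-5-oxooxolan-3-yl]-3-iodo-1-[(triethylsilyl)oxy]but-3-en-2-yl (2Z)-2-methylbut-2-enoate | C=C1C(=O)O[C@H](C[C@@]2(C)O[C@@H]2CCO[Si](C)(C)C(C)(C)C)[C@H]1[C@H](O[Si](CC)(CC)CC)[C@H](OC(=O)/C(C)=C\C)C(I)=C | intermediate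
28 | (1S,2S)-1-hydroxy-1-[(2R,3R)-2-{[(2R,3R)-3-(2-hydroxyethyl)-2-methyloxiran-2-yl]methyl}-4-methylidene-5-oxooxolan-3-yl]-3-iodobut-3-en-2-yl (2Z)-2-methylbut-2-enoate | C=C1C(=O)O[C@H](C[C@@]2(C)O[C@@H]2CCO)[C@H]1[C@H](O)[C@H](OC(=O)/C(C)=C\C)C(I)=C | intermediate
29 | (1S,2S)-1-hydroxy-3-iodo-1-[(2R,3R)-4-methylidene-2-{[(2R,3R)-2-methyl-3-(2-oxoethyl)oxiran-2-yl]methyl}-5-oxooxolan-3-yl]but-3-en-2-yl (2Z)-2-methylbut-2-enoate | C=C1C(=O)O[C@H](C[C@@]2(C)O[C@@H]2CC=O)[C@H]1[C@H](O)[C@H](OC(=O)/C(C)=C\C)C(I)=C | intermediate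
30 | C4-dichlorochromium analogue of 29 (iodine replaced by CrCl2; configuration as in 29) | C=C1C(=O)O[C@H](C[C@@]2(C)O[C@@H]2CC=O)[C@H]1[C@H](O)[C@H](OC(=O)/C(C)=C\C)C([Cr](Cl)Cl)=C | intermediate (not isolated)
31 | (1R,5R,6S,7R,8R,10R)-5-angeloyloxy-1,10-epoxy-3,6-dihydroxygermacra-4(15),11(13)-dien-12,8-olide (C3 epimer mixture; locants as defined above) | C=C1C(=O)O[C@@H]2C[C@@]3(C)O[C@@H]3CC(O)C(=C)[C@@H](OC(=O)/C(C)=C\C)[C@@H](O)[C@@H]12 | intermediate
32 | (1R,5R,6S,7R,8R,10R)-5-angeloyloxy-1,10-epoxy-6-hydroxy-3-oxogermacra-4(15),11(13)-dien-12,8-olide (CNP0348992.2; locants as defined above) | C=C1C(=O)O[C@@H]2C[C@@]3(C)O[C@@H]3CC(=O)C(=C)[C@@H](OC(=O)/C(C)=C\C)[C@@H](O)[C@@H]12 | target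

**Step count**

Total step count: 18 (fragment A: steps 1–6; fragment B: steps 7–12; coupling and endgame: steps 13–18).
Longest linear sequence: 12 steps (steps 1–6 then 13–18, or equally steps 7–12 then 13–18).

**Steps most likely to fail, with fallbacks**

Step 12 (ring-closing metathesis). The ring closure has to engage an electron-poor, 1,1-disubstituted 2-(bromomethyl)acrylate next to an allylic bromide and a vinyl iodide, and it depends on the delicate acylation of step 11. The fallback sets out from 17 and builds the ring first and the bromomethyl group afterwards. Compound 17 is acylated with acryloyl chloride and iPr2NEt to (3S,4S)-2-iodo-4-[(triethylsilyl)oxy]hexa-1,5-dien-3-yl prop-2-enoate F1. The much easier disubstituted enoate is closed with the second-generation Grubbs catalyst RuCl2(H2IMes)(PCy3)(=CHPh) to (5S,6S)-6-(1-iodoethenyl)-5-[(triethylsilyl)oxy]-5,6-dihydro-2H-pyran-2-one F2. C13 is then introduced by Morita–Baylis–Hillman hydroxymethylation (aqueous CH2O, DMAP or Bu3P, THF/H2O) to give (5S,6S)-3-(hydroxymethyl)-6-(1-iodoethenyl)-5-[(triethylsilyl)oxy]-5,6-dihydro-2H-pyran-2-one F3, and an Appel bromination (CBr4, PPh3) converts it into 21, where the route is rejoined.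

Step 13 (fragment coupling). The β,γ-epoxy aldehyde 10 may not survive the Lewis-acidic trivalent chromium salts (β-elimination or Meinwald rearrangement). If the aldehyde is consumed slowly, the allylchromium 22 can also lose the neighbouring silyloxy group by 1,4-elimination. A further risk is the facial selectivity at C7: the adjacent OTES group and the 1,3-related iodovinyl group direct to opposite faces, and the route relies on the adjacent group dominating. The fallback postpones the epoxide and sets out from 7. DDQ gives (3E)-6-{[tert-butyl(dimethyl)silyl]oxy}-3-methylhex-3-en-1-ol F4, and Dess–Martin oxidation gives the more robust β,γ-unsaturated aldehyde (3E)-6-{[tert-butyl(dimethyl)silyl]oxy}-3-methylhex-3-enal F5. The same CrCl2-mediated coupling with 21 followed by the DBU lactone switch gives (4S,5R)-5-[(2E)-5-{[tert-butyl(dimethyl)silyl]oxy}-2-methylpent-2-en-1-yl]-4-{(1S,2S)-2-hydroxy-3-iodo-1-[(triethylsilyl)oxy]but-3-en-1-yl}-3-methylideneoxolan-2-one F6. Shi epoxidation with the D-fructose-derived ketone, acting on the only electron-rich alkene, then returns to 24.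

Step 17 (macrocyclisation). A strained ten-membered ring has to close onto a fragile β,γ-epoxy aldehyde, and the alkenylchromium 30 carries an allylic angelate that could be expelled to give an allene. The fallback closes the ring before the epoxide exists and epoxidises last, as in germacradienolide chemistry. It sets out from 7 and 21 and follows the step 13 fallback as far as its alkene lactone (F6 there), which is not epoxidised. F6 is angeloylated as in step 14 to (1S,2S)-1-[(2R,3S)-2-[(2E)-5-{[tert-butyl(dimethyl)silyl]oxy}-2-methylpent-2-en-1-yl]-4-methylidene-5-oxooxolan-3-yl]-3-iodo-1-[(triethylsilyl)oxy]but-3-en-2-yl (2Z)-2-methylbut-2-enoate F7. Desilylation with HF·pyridine gives the diol (1S,2S)-1-hydroxy-1-[(2R,3R)-2-[(2E)-5-hydroxy-2-methylpent-2-en-1-yl]-4-methylidene-5-oxooxolan-3-yl]-3-iodobut-3-en-2-yl (2Z)-2-methylbut-2-enoate F8, and TEMPO/PhI(OAc)2 oxidation gives the aldehyde (1S,2S)-1-hydroxy-3-iodo-1-[(2R,3R)-4-methylidene-2-[(2E)-2-methyl-5-oxopent-2-en-1-yl]-5-oxooxolan-3-yl]but-3-en-2-yl (2Z)-2-methylbut-2-enoate F9. CrCl2/NiCl2 cyclisation gives the macrocyclic allylic alcohol (1(10)E)-5-angeloyloxy-3,6-dihydroxygermacra-1(10),4(15),11(13)-trien-12,8-olide F10, and MnO2 gives the dienone (1(10)E)-5-angeloyloxy-6-hydroxy-3-oxogermacra-1(10),4(15),11(13)-trien-12,8-olide F11. Epoxidation of the electron-rich C1=C10 alkene (mCPBA, NaHCO3, CH2Cl2, 0 °C, peripheral attack on the E-alkene) then gives 32 directly; the face selectivity of this last epoxidation is substrate-controlled and would have to be confirmed.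

Further compounds
F1 | step 12 | (3S,4S)-2-iodo-4-[(triethylsilyl)oxy]hexa-1,5-dien-3-yl prop-2-enoate | C=CC(=O)O[C@H](C(I)=C)[C@@H](O[Si](CC)(CC)CC)C=C
F2 | step 12 | (5S,6S)-6-(1-iodoethenyl)-5-[(triethylsilyl)oxy]-5,6-dihydro-2H-pyran-2-one | C=C(I)[C@H]1OC(=O)C=C[C@@H]1O[Si](CC)(CC)CC
F3 | step 12 | (5S,6S)-3-(hydroxymethyl)-6-(1-iodoethenyl)-5-[(triethylsilyl)oxy]-5,6-dihydro-2H-pyran-2-one | C=C(I)[C@H]1OC(=O)C(CO)=C[C@@H]1O[Si](CC)(CC)CC
F4 | step 13 | (3E)-6-{[tert-butyl(dimethyl)silyl]oxy}-3-methylhex-3-en-1-ol | OCC/C(C)=C/CCO[Si](C)(C)C(C)(C)C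
F5 | step 13 | (3E)-6-{[tert-butyl(dimethyl)silyl]oxy}-3-methylhex-3-enal | O=CC/C(C)=C/CCO[Si](C)(C)C(C)(C)C
F6 | step 13 | (4S,5R)-5-[(2E)-5-{[tert-butyl(dimethyl)silyl]oxy}-2-methylpent-2-en-1-yl]-4-{(1S,2S)-2-hydroxy-3-iodo-1-[(triethylsilyl)oxy]but-3-en-1-yl}-3-methylideneoxolan-2-one | C=C1C(=O)O[C@H](C/C(C)=C/CCO[Si](C)(C)C(C)(C)C)[C@H]1[C@H](O[Si](CC)(CC)CC)[C@H](O)C(I)=C
F7 | step 17 | (1S,2S)-1-[(2R,3S)-2-[(2E)-5-{[tert-butyl(dimethyl)silyl]oxy}-2-methylpent-2-en-1-yl]-4-methylidene-5-oxooxolan-3-yl]-3-iodo-1-[(triethylsilyl)oxy]but-3-en-2-yl (2Z)-2-methylbut-2-enoate | C=C1C(=O)O[C@H](C/C(C)=C/CCO[Si](C)(C)C(C)(C)C)[C@H]1[C@H](O[Si](CC)(CC)CC)[C@H](OC(=O)/C(C)=C\C)C(I)=C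
F8 | step 17 | (1S,2S)-1-hydroxy-1-[(2R,3R)-2-[(2E)-5-hydroxy-2-methylpent-2-en-1-yl]-4-methylidene-5-oxooxolan-3-yl]-3-iodobut-3-en-2-yl (2Z)-2-methylbut-2-enoate | C=C1C(=O)O[C@H](C/C(C)=C/CCO)[C@H]1[C@H](O)[C@H](OC(=O)/C(C)=C\C)C(I)=C
F9 | step 17 | (1S,2S)-1-hydroxy-3-iodo-1-[(2R,3R)-4-methylidene-2-[(2E)-2-methyl-5-oxopent-2-en-1-yl]-5-oxooxolan-3-yl]but-3-en-2-yl (2Z)-2-methylbut-2-enoate | C=C1C(=O)O[C@H](C/C(C)=C/CC=O)[C@H]1[C@H](O)[C@H](OC(=O)/C(C)=C\C)C(I)=C
F10 | step 17 | (1(10)E,5R,6S,7R,8R)-5-angeloyloxy-3,6-dihydroxygermacra-1(10),4(15),11(13)-trien-12,8-olide (C3 epimer mixture; locants as defined above) | C=C1C(=O)O[C@@H]2C/C(C)=C/CC(O)C(=C)[C@@H](OC(=O)/C(C)=C\C)[C@@H](O)[C@@H]12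
F11 | step 17 | (1(10)E,5R,6S,7R,8R)-5-angeloyloxy-6-hydroxy-3-oxogermacra-1(10),4(15),11(13)-trien-12,8-olide (locants as defined above) | C=C1C(=O)O[C@@H]2C/C(C)=C/CC(=O)C(=C)[C@@H](OC(=O)/C(C)=C\C)[C@@H](O)[C@@H]12
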